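The data were generated by integration from invented constants, noise included.

At early times target trailed the starting material spent: the ash run showed 51.2% at 1.50 min. Later the ratio barely moved, reading 55.8% at 3.00 min and 56.8% at 5.00 min. So I froze it. At 6.00 min the ash run read 55.5% for this keep, target found over starting material spent, a running selectivity. The birch run read 55.0% at 6.00 min.

the same everywhere: starting material 0.46 M

|  | partner | remark | time |
|---|---|---|---|
| alder | 0.21 M | run made earlier |  |
| birch | 0.57 M | run made earlier |  |
| ash | 1.3 M | run made earlier |  |
| Wednesday's | 0.250 M |  | 12 min |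
| Saturday's | 0.400 M |  | 12 min |
| Sunday's | 0.600 M |  | 12 min |
| Friday's | 1.00 M |  | 12 min |
| Tuesday's | 1.50 M |  | 12 min |

| run | time / min | target / % | starting material / % |
|---|---|---|---|
| alder | 0.500 | 1.9 | 88.6 |
| alder | 1.00 | 4.0 | 78.8 |
| alder | 2.50 | 14.8 | 51.0 |
| alder | 6.00 | 29.1 | 13.8 |
| birch | 0.833 | 2.9 | 79.8 |
| birch | 2.00 | 19.6 | 56.7 |
| birch | 4.00 | 37.2 | 28.2 |
| birch | 6.00 | 46.9 | 14.8 |
| ash | 1.50 | 17.4 | 66.0 |
| ash | 3.00 | 35.0 | 37.3 |
| ash | 5.00 | 46.5 | 18.1 |
| ash | 6.00 | 49.1 | 11.5 |

(readings scatter by 1 percentage point)

- "hardly changes" means that all values lie within two and a half points (for a concentration: within two and a half percent of the largest)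

1. amount of target at the end, in percent of the starting material charged for Wednesday's, Saturday's, Sunday's, Friday's, Tuesday's, in this order
2. the course of these numbers from the first flask to the last (falls, then rises / hardly changes / rises, then falls / rises all the way / falls all the way)

Which numbers had to be known well? I took the time first. At 6.00 min the runs held 13.8%, 14.8% and 11.5% of starting material. The asked time is twice that, so I squared the alder reading and expected 1.90% left. An error as large as that left-over would move target by 1.1 percentage points.

The partner charge mattered at the low end. At 6.00 min the birch run held 18 points more target than the alder run, but the ash run held just 2.2 points more than the birch run. Wednesday's flask, at 0.250 M, sat near the alder charge, where the keep read 33.8%.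

The keep itself mattered too. On Sunday's, Friday's and Tuesday's flasks I took a point of keep as a point of target. So I reckoned 54.4% there, and Wednesday's flask well below that estimate.

The forecast gave 40%, 50%, 53%, 51% and 47%, a row that rises, then falls, and expected “a rise, a broad maximum near 0.6 M, then a gentle fall”. My estimate for Sunday's flask lay 1.4 points above its 53%.

The flasks gave 38.2%, 54.5%, 56.2%, 53.3% and 51.5%, so the row rises, then falls, turning at 0.51 M of partner.

    open intermediate + second intermediate → target (k = 0.0440 L mol⁻¹ s⁻¹)
    starting material → open intermediate (k = 0.00430 s⁻¹)
    partner → second intermediate (k = 0.0120 s⁻¹)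
    starting material + target → side product (k = 0.0120 L mol⁻¹ s⁻¹)

Sunday's flask had 0.91% of its starting material left, so the keep gave 55.0% against the 56.2% found. Wednesday's flask had a keep of 38.8%, which is 17 points under the frozen value. At 12.0 min Wednesday's flask still held 30.5% as open intermediate, beside 0.00594 M of second intermediate.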